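**Retrosynthetic overview**

1. Target 18 ⇐ phenol 17 by bromination at the two free positions ortho and para to OH.
2. Feature used: in 17 the phenol O lies on the same face of the cyclopentane (C1–C5) as the cyclopropane carbon C6 and within reach of bridgehead C1. The C1–C6 bond is therefore disconnected while an O–C1 bond is formed, which leads to the cis-fused cyclopenta[b]benzofuran 15 with CH2SnBu3 on C5 on the oxygen face.
3. 15 ⇐ exocyclic alkene 10 (C5=C6) by hydroboration from the convex face, mesylation and stannyl anion displacement; 10 ⇐ phenol allylic alcohol 9 by SN1′ closure of O–C1.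
4. 9 ⇐ enaminone 5 by MeLi addition with 1,3-carbonyl transposition (the blocking-group carbon becomes C6), reduction and O-demethylation; 5 ⇐ 3 + 4 by asymmetric Pd α-arylation, which sets C2.
5. Ring order: cyclopentane bought, arene attached at C2 (step 2), dihydrofuran closed (step 6), cyclopropane closed as the dihydrofuran opens (step 10).

Key step: step 10

Numbering used below (bicyclohexane of the target): C1 methyl-bearing bridgehead, C2 aryl-bearing carbon, C3/C4 ring CH2, C5 bridgehead CH, C6 cyclopropane CH2.

Assumption: which antipode of the binaphthyl ligand gives the (2S) ketone in step 2 has to be settled in a trial run; that antipode is the one used.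

**Step 1**
Reactants: 1 2-methylcyclopentanone
Product: 3 (E)-2-methyl-5-[(N-methylanilino)methylidene]cyclopentan-1-one, via sodium hydroxymethylene enolate 2 (not isolated)
Conditions: NaH, HCO2Et, cat. EtOH, THF, 0 °C → rt; then PhNHMe·HCl, rt
Reagents that add atoms: ethyl formate CCOC=O; N-methylanilinium chloride C[NH2+]c1ccccc1.[Cl-]
Why: Claisen formylation can end only at the CH2 side, since only that β-keto aldehyde is held as a stabilised enolate, and the salt then condenses with the secondary amine to the vinylogous amide that blocks C5 and whose carbon is kept as C6.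

**Step 2**
Reactants: 3 (E)-2-methyl-5-[(N-methylanilino)methylidene]cyclopentan-1-one; 4 2-bromo-5-methylanisole
Product: 5 (2S,5E)-2-(2-methoxy-4-methylphenyl)-2-methyl-5-[(N-methylanilino)methylidene]cyclopentan-1-one
Conditions: Pd2(dba)3 (2 mol%), 2-(dicyclohexylphosphino)-2′-(dimethylamino)-1,1′-binaphthyl (5 mol%, enantiomer chosen for the 2S configuration of 5), NaOt-Bu, toluene, rt → 50 °C
Reagents that add atoms: none
Why: Buchwald-type Pd-catalysed asymmetric α-arylation of an α′-blocked 2-alkylcyclopentanone, in which only the C2 enolate can form and the chiral monophosphine on the arylpalladium enolate decides which enolate face enters C–C reductive elimination, so setting the quaternary C2 centre.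

**Step 3**
Reactants: 5 (2S,5E)-2-(2-methoxy-4-methylphenyl)-2-methyl-5-[(N-methylanilino)methylidene]cyclopentan-1-one
Product: 7 (3R)-3-(2-methoxy-4-methylphenyl)-2,3-dimethylcyclopent-1-ene-1-carbaldehyde, via tertiary carbinol 1,2-adduct 6 (not isolated)
Conditions: MeLi, THF, −78 → 0 °C; then 2 M HCl, THF, rt
Reagents that add atoms: methyllithium [Li]C
Why: MeLi adds 1,2 to the vinylogous amide carbonyl (this is the C1 methyl) and acid then expels water through the vinylogous iminium ion and hydrolyses it, a Stork–Danheiser-type 1,3-carbonyl transposition that turns the blocking group into the C6 aldehyde without touching C2.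

**Step 4**
Reactants: 7 (3R)-3-(2-methoxy-4-methylphenyl)-2,3-dimethylcyclopent-1-ene-1-carbaldehyde
Product: 8 [(3R)-3-(2-methoxy-4-methylphenyl)-2,3-dimethylcyclopent-1-en-1-yl]methanol
Conditions: NaBH4, CeCl3·7H2O, MeOH, 0 °C
Reagents that add atoms: none
Why: Luche 1,2-reduction of the fully substituted enal, with no stereocentre formed.

**Step 5**
Reactants: 8 [(3R)-3-(2-methoxy-4-methylphenyl)-2,3-dimethylcyclopent-1-en-1-yl]methanol
Product: 9 2-[(1R)-3-(hydroxymethyl)-1,2-dimethylcyclopent-2-en-1-yl]-5-methylphenol
Conditions: NaSEt, DMF, 120 °C; aq. NH4Cl work-up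
Reagents that add atoms: none
Why: SN2 attack of thiolate on the O-methyl group (aryl methyl ether cleavage) frees the phenol, while the allylic alcohol and the tetrasubstituted alkene are inert to base.

**Step 6**
Reactants: 9 2-[(1R)-3-(hydroxymethyl)-1,2-dimethylcyclopent-2-en-1-yl]-5-methylphenol
Product: 10 (3aS,8bS)-3a,6,8b-trimethyl-3-methylidene-2,3,3a,8b-tetrahydro-1H-cyclopenta[b][1]benzofuran
Conditions: CSA (10 mol%), 4 Å MS, CH2Cl2 (0.01 M), 0 °C → rt
Reagents that add atoms: none
Why: Acid-catalysed dehydrative SN1′ cycloetherification, in which the allylic alcohol ionises to the C6–C5–C1 allyl cation, closure at C6 would need a bridgehead alkene, and the phenol therefore closes 5-exo on tertiary C1 from the aryl face (only a cis-fused 5/5 system can form), which sets C1 and leaves the exocyclic C5=C6 alkene.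

**Step 7**
Reactants: 10 (3aS,8bS)-3a,6,8b-trimethyl-3-methylidene-2,3,3a,8b-tetrahydro-1H-cyclopenta[b][1]benzofuran
Product: 12 [(3R,3aS,8bS)-3a,6,8b-trimethyl-2,3,3a,8b-tetrahydro-1H-cyclopenta[b][1]benzofuran-3-yl]methanol, via B-alkyl-9-BBN borane 11 (not isolated)
Conditions: 9-BBN, THF, rt → 60 °C; then 3 M NaOH, 30% H2O2, 0 °C → rt
Reagents that add atoms: hydrogen peroxide OO
Why: Anti-Markovnikov hydroboration–oxidation in which the bulky borane should add from the convex face of the cis-fused tricycle (the face away from the benzofuran flap), so that hydrogen enters C5 from that face and the CH2OH group ends on the oxygen face, which sets C5.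

**Step 8**
Reactants: 12 [(3R,3aS,8bS)-3a,6,8b-trimethyl-2,3,3a,8b-tetrahydro-1H-cyclopenta[b][1]benzofuran-3-yl]methanol
Product: 13 [(3R,3aS,8bS)-3a,6,8b-trimethyl-2,3,3a,8b-tetrahydro-1H-cyclopenta[b][1]benzofuran-3-yl]methyl methanesulfonate
Conditions: MsCl, Et3N, CH2Cl2, 0 °C
Reagents that add atoms: methanesulfonyl chloride CS(=O)(=O)Cl
Why: Sulfonylation of an unhindered primary alcohol, with no stereocentre involved.

**Step 9**
Reactants: 13 [(3R,3aS,8bS)-3a,6,8b-trimethyl-2,3,3a,8b-tetrahydro-1H-cyclopenta[b][1]benzofuran-3-yl]methyl methanesulfonate; 14 tributyltin hydride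
Product: 15 tributyl{[(3S,3aS,8bS)-3a,6,8b-trimethyl-2,3,3a,8b-tetrahydro-1H-cyclopenta[b][1]benzofuran-3-yl]methyl}stannane
Conditions: 14, LDA, THF, 0 °C; then 13, −78 → 0 °C
Reagents that add atoms: none
Why: SN2 displacement of a primary mesylate by the soft tributylstannyl anion (stannyl anion alkylation), which leaves C5 and the aryl ether untouched; the change of descriptor at C3 is only a change of CIP priority.

**Step 10**
Reactants: 15 tributyl{[(3S,3aS,8bS)-3a,6,8b-trimethyl-2,3,3a,8b-tetrahydro-1H-cyclopenta[b][1]benzofuran-3-yl]methyl}stannane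
Product: 17 2-[(1S,2R,5R)-1,2-dimethylbicyclo[3.1.0]hexan-2-yl]-5-methylphenol, via aryl trimethylsilyl ether 16 (not isolated)
Conditions: TMSOTf (1.3 equiv), 2,6-di-tert-butyl-4-methylpyridine (1.5 equiv), CH2Cl2, −78 → 0 °C; then K2CO3, MeOH, 0 °C
Reagents that add atoms: none
Why: Proposed new method: TMSOTf silylates the dihydrofuran oxygen and the tertiary C1–O bond ionises to a cation at C1 that is still tethered to the aryl silyl ether through C2; the C6–Sn bond, which sits on the face the oxygen has left and can point its back lobe into the empty p orbital when CH2SnBu3 is pseudoaxial on C5, then forms C1–C6 in a 3-exo closure with loss of Bu3Sn+ as its triflate, so the cyclopropane closes as the furan ring opens. The closest known reactions are the 1,3-eliminations of γ-stannyl tertiary alcohols and sulfonates to cyclopropanes and, run backwards, the acid-mediated closure of aryl cyclopropanes of this kind to cis-fused dihydrobenzofurans; an aryl ether as the leaving group of such an elimination has not been shown. The re-formed C1 stereocentre is controlled by C5, because C6 can reach the planar cation only from the face on which it already stands, and as oxygen and aryl shared that face the cyclopropane must end cis to the aryl group, with C2 and C5 untouched. The step needs closure to win over 1,2-hydride shift from C5 (which would give a β-stannyl cation and then an alkene), aryl or methyl migration from C2 and E1 loss of a proton; this should be secured by the pseudoaxial C6–Sn bond being aligned with the cation while C5–H lies near its nodal plane (the conformer that also avoids strain with the C1 methyl), by the low temperature and by the non-nucleophilic counter-ion. The hindered pyridine keeps the medium free of triflic acid and the phenol leaves the reaction capped as its silyl ether, so the acid-labile cyclopropyl phenol cannot close back to a C5-methyl dihydrobenzofuran before basic methanolysis frees it.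

**Step 11**
Reactants: 17 2-[(1S,2R,5R)-1,2-dimethylbicyclo[3.1.0]hexan-2-yl]-5-methylphenol
Product: 18 2,4-dibromo-6-[(1S,2R,5R)-1,2-dimethylbicyclo[3.1.0]hexan-2-yl]-3-methylphenol
Conditions: NBS (2.1 equiv), NaHCO3, MeCN, 0 °C → rt, dark
Reagents that add atoms: N-bromosuccinimide O=C1CCC(=O)N1Br
Why: Electrophilic aromatic bromination directed by the free OH to its only open ortho and para positions (both flank the methyl group), with bicarbonate keeping the medium free of acid so that the cyclopropane is not opened.

**Compound list**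

1 | 2-methylcyclopentanone | CC1CCCC1=O | starting material
2 | 2-(hydroxymethylidene)-5-methylcyclopentan-1-one (present as its sodium enolate) | CC1CCC(=CO)C1=O | intermediate
3 | (E)-2-methyl-5-[(N-methylanilino)methylidene]cyclopentan-1-one | CC1CC/C(=C\N(C)c2ccccc2)C1=O | intermediate
4 | 2-bromo-5-methylanisole | COc1cc(C)ccc1Br | starting material
5 | (2S,5E)-2-(2-methoxy-4-methylphenyl)-2-methyl-5-[(N-methylanilino)methylidene]cyclopentan-1-one | COc1cc(C)ccc1[C@]1(C)CC/C(=C\N(C)c2ccccc2)C1=O | intermediate
6 | (2S,5E)-2-(2-methoxy-4-methylphenyl)-1,2-dimethyl-5-[(N-methylanilino)methylidene]cyclopentan-1-ol (present as lithium alkoxide, C1 epimers) | COc1cc(C)ccc1[C@]1(C)CC/C(=C\N(C)c2ccccc2)C1(C)O | intermediate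
7 | (3R)-3-(2-methoxy-4-methylphenyl)-2,3-dimethylcyclopent-1-ene-1-carbaldehyde | COc1cc(C)ccc1[C@]1(C)CCC(C=O)=C1C | intermediate
8 | [(3R)-3-(2-methoxy-4-methylphenyl)-2,3-dimethylcyclopent-1-en-1-yl]methanol | COc1cc(C)ccc1[C@]1(C)CCC(CO)=C1C | intermediate
9 | 2-[(1R)-3-(hydroxymethyl)-1,2-dimethylcyclopent-2-en-1-yl]-5-methylphenol | Cc1ccc([C@]2(C)CCC(CO)=C2C)c(O)c1 | intermediate
10 | (3aS,8bS)-3a,6,8b-trimethyl-3-methylidene-2,3,3a,8b-tetrahydro-1H-cyclopenta[b][1]benzofuran | Cc1ccc2c(c1)O[C@@]1(C)C(=C)CC[C@@]21C | intermediate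
11 | 9-{[(3S,3aS,8bS)-3a,6,8b-trimethyl-2,3,3a,8b-tetrahydro-1H-cyclopenta[b][1]benzofuran-3-yl]methyl}-9-borabicyclo[3.3.1]nonane | Cc1ccc2c(c1)O[C@@]1(C)[C@@H](CB3C4CCCC3CCC4)CC[C@@]21C | intermediate
12 | [(3R,3aS,8bS)-3a,6,8b-trimethyl-2,3,3a,8b-tetrahydro-1H-cyclopenta[b][1]benzofuran-3-yl]methanol | Cc1ccc2c(c1)O[C@@]1(C)[C@@H](CO)CC[C@@]21C | intermediate
13 | [(3R,3aS,8bS)-3a,6,8b-trimethyl-2,3,3a,8b-tetrahydro-1H-cyclopenta[b][1]benzofuran-3-yl]methyl methanesulfonate | Cc1ccc2c(c1)O[C@@]1(C)[C@@H](COS(C)(=O)=O)CC[C@@]21C | intermediate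
14 | tributyltin hydride | CCCC[SnH](CCCC)CCCC | starting material
15 | tributyl{[(3S,3aS,8bS)-3a,6,8b-trimethyl-2,3,3a,8b-tetrahydro-1H-cyclopenta[b][1]benzofuran-3-yl]methyl}stannane | Cc1ccc2c(c1)O[C@@]1(C)[C@@H](C[Sn](CCCC)(CCCC)CCCC)CC[C@@]21C | intermediate
16 | {2-[(1S,2R,5R)-1,2-dimethylbicyclo[3.1.0]hexan-2-yl]-5-methylphenoxy}trimethylsilane | Cc1ccc([C@]2(C)CC[C@@H]3C[C@@]32C)c(O[Si](C)(C)C)c1 | intermediate
17 | 2-[(1S,2R,5R)-1,2-dimethylbicyclo[3.1.0]hexan-2-yl]-5-methylphenol | Cc1ccc([C@]2(C)CC[C@@H]3C[C@@]32C)c(O)c1 | intermediate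
18 | 2,4-dibromo-6-[(1S,2R,5R)-1,2-dimethylbicyclo[3.1.0]hexan-2-yl]-3-methylphenol | Cc1c(Br)cc([C@]2(C)CC[C@@H]3C[C@@]32C)c(O)c1Br | target

**Step count**

Total steps: 11. Longest linear sequence: 11 steps (1 → 18).

**Steps most likely to fail**

1. Step 10 (proposed new method). The ether may fail to ionise under aprotic conditions, or the cation may leave by hydride shift and loss of tin, by aryl or methyl migration, or by proton loss before the C6–Sn bond closes. The fallback uses known chemistry and sets out from 7. Tsuji–Wilkinson decarbonylation (RhCl(PPh3)3, toluene, reflux) should give 1-[(1R)-1,2-dimethylcyclopent-2-en-1-yl]-2-methoxy-4-methylbenzene F1. Thiolate demethylation (NaSEt, DMF, 120 °C) should then give 2-[(1R)-1,2-dimethylcyclopent-2-en-1-yl]-5-methylphenol F2. A hydroxyl-directed Simmons–Smith–Furukawa cyclopropanation (Et2Zn, CH2I2, CH2Cl2, 0 °C), in which the zinc phenoxide delivers the methylene to the alkene face on the aryl side, comes back to the route at 17.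

2. Step 2. The ortho-methoxy group of 4 may slow the coupling and erode the enantioface selection in the reductive elimination. The fallback replaces catalyst control by a covalent resolution and sets out from 1. Formylation as in step 1 (through 2) and condensation with (S)-N-methyl-1-phenylethylamine hydrochloride should give (5E)-2-methyl-5-({methyl[(1S)-1-phenylethyl]amino}methylidene)cyclopentan-1-one F3. Arylation with 4 under an achiral catalyst (Pd2(dba)3, rac-BINAP, NaOt-Bu) should give two diastereomers: (2S,5E)-2-(2-methoxy-4-methylphenyl)-2-methyl-5-({methyl[(1S)-1-phenylethyl]amino}methylidene)cyclopentan-1-one F4 and its (2R) epimer (2R,5E)-2-(2-methoxy-4-methylphenyl)-2-methyl-5-({methyl[(1S)-1-phenylethyl]amino}methylidene)cyclopentan-1-one F5. These are separated by crystallisation or preparative chromatography on silica. F4 under the conditions of step 3 comes back to the route at 7, with the chiral amine released for recovery.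

3. Step 7. The borane may attack the concave face as well, which would place C6 trans to the oxygen and lead to the wrong cyclopropane in step 10. The fallback replaces kinetic facial selection by thermodynamic control and sets out from 10. Hydroboration–oxidation with BH3·SMe2 gives 12 mixed with its C3 epimer [(3S,3aS,8bS)-3a,6,8b-trimethyl-2,3,3a,8b-tetrahydro-1H-cyclopenta[b][1]benzofuran-3-yl]methanol F6. Dess–Martin oxidation of the mixture gives (3R,3aS,8bS)-3a,6,8b-trimethyl-2,3,3a,8b-tetrahydro-1H-cyclopenta[b][1]benzofuran-3-carbaldehyde F7 together with its epimer (3S,3aS,8bS)-3a,6,8b-trimethyl-2,3,3a,8b-tetrahydro-1H-cyclopenta[b][1]benzofuran-3-carbaldehyde F8. DBU in CH2Cl2 should equilibrate these towards F8, whose formyl group sits beside the ring oxygen and not beside the angular methyl. Reduction with NaBH4 in MeOH comes back to the route at 12. Any material that opens by reversible β-aryloxy elimination is reduced to 9 in the same operation and re-enters at step 6.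

**Further compounds**

F1 | step 10 | 1-[(1R)-1,2-dimethylcyclopent-2-en-1-yl]-2-methoxy-4-methylbenzene | COc1cc(C)ccc1[C@]1(C)CCC=C1C
F2 | step 10 | 2-[(1R)-1,2-dimethylcyclopent-2-en-1-yl]-5-methylphenol | Cc1ccc([C@]2(C)CCC=C2C)c(O)c1
F3 | step 2 | (5E)-2-methyl-5-({methyl[(1S)-1-phenylethyl]amino}methylidene)cyclopentan-1-one | CC1CC/C(=C\N(C)[C@@H](C)c2ccccc2)C1=O
F4 | step 2 | (2S,5E)-2-(2-methoxy-4-methylphenyl)-2-methyl-5-({methyl[(1S)-1-phenylethyl]amino}methylidene)cyclopentan-1-one | COc1cc(C)ccc1[C@]1(C)CC/C(=C\N(C)[C@@H](C)c2ccccc2)C1=O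
F5 | step 2 | (2R,5E)-2-(2-methoxy-4-methylphenyl)-2-methyl-5-({methyl[(1S)-1-phenylethyl]amino}methylidene)cyclopentan-1-one | COc1cc(C)ccc1[C@@]1(C)CC/C(=C\N(C)[C@@H](C)c2ccccc2)C1=O
F6 | step 7 | [(3S,3aS,8bS)-3a,6,8b-trimethyl-2,3,3a,8b-tetrahydro-1H-cyclopenta[b][1]benzofuran-3-yl]methanol | Cc1ccc2c(c1)O[C@@]1(C)[C@H](CO)CC[C@@]21C
F7 | step 7 | (3R,3aS,8bS)-3a,6,8b-trimethyl-2,3,3a,8b-tetrahydro-1H-cyclopenta[b][1]benzofuran-3-carbaldehyde | Cc1ccc2c(c1)O[C@@]1(C)[C@H](C=O)CC[C@@]21C
F8 | step 7 | (3S,3aS,8bS)-3a,6,8b-trimethyl-2,3,3a,8b-tetrahydro-1H-cyclopenta[b][1]benzofuran-3-carbaldehyde | Cc1ccc2c(c1)O[C@@]1(C)[C@@H](C=O)CC[C@@]21C
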